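The data were computed for an exercise, and the scatter is random.

In a one-step world every L lost becomes D, so D passes L at half of the charge, but the spring and midnight runs lost L to other things as well, and this changes the line. I therefore divided D gained by L lost, a share in which time drops out, the selectivity of the flask towards D, which I called the share. The last readings gave 76.0% in spring and 71.1% in midnight, and I carried 73.6%. With that share D led once the fraction of L left fell below the share divided by one plus the share, which was 42.4%.

| flask | L | J | Q | temperature | remark | time |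
|---|---|---|---|---|---|---|
| spring | 0.70 M | 0.60 M | 0.15 M | 40 °C | run made earlier |  |
| midnight | 1.1 M | 0.60 M | 0.15 M | 51 °C | run made earlier |  |
| green | 0.50 M | 0.600 M | 0.150 M | 35 °C |  | 40 h |
| violet | 0.50 M | 0.600 M | 0.150 M | 55 °C |  | 40 h |

| run | time / h | X / % | L / % | E / % | D / % |
|---|---|---|---|---|---|
| spring | 5.00 | 0 | 90.4 | 1.9 | 6.0 |
| spring | 10.0 | 3.4 | 84.3 | 2.6 | 11.0 |
| spring | 15.0 | 4.4 | 78.0 | 4.6 | 13.5 |
| spring | 20.0 | 3.9 | 75.2 | 4.3 | 16.5 |
| spring | 25.0 | 6.4 | 70.7 | 4.7 | 19.3 |
| spring | 30.0 | 5.6 | 70.4 | 2.6 | 22.5 |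
| midnight | 1.00 | 0.1 | 95.5 | 1.4 | 3.0 |
| midnight | 2.00 | 0 | 92.1 | 1.7 | 6.8 |
| midnight | 4.00 | 0.4 | 84.8 | 4.3 | 9.8 |
| midnight | 5.00 | 2.9 | 83.9 | 4.9 | 11.6 |
| midnight | 10.0 | 3.7 | 74.1 | 2.9 | 17.2 |
| midnight | 15.0 | 3.6 | 70.6 | 1.6 | 20.9 |

(scatter of a reading: 1 percentage point)

1. which of these there is most of at the end, counted by the L in it, green (L / X / E / D)
2. which of these there is most of at the end, counted by the L in it, violet (L / X / E / D)
3. final amount of the leader among these, as a percentage of the L charged, in green
4. final amount of the leader among these, as a percentage of the L charged, in violet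

The clock remained, and I read it as a ladder. The upper rung was the opening, where the readings of midnight showed a loss of 0.0450 h⁻¹ of its charge and those of spring 0.0192 h⁻¹. Below it came the tail, slower at 0.00700 h⁻¹ in midnight and slower at 0.00480 h⁻¹ in spring. Midnight, which differed from spring in its charge of L as well as in its temperature, reached about the same fraction of L in 15.0 h as spring in 30.0 h, and I scaled time by that factor as if temperature were the one difference. Green's 40 h then equalled 29.2 h of spring, which put L near 70.4%, above the line, with D near 21.8%. Violet's time equalled 51.5 h of midnight, and running the tail straight on put L at 45.1%, so I called L narrowly ahead of D at 40.4%.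

The forecast gave L at 72% in green but D at 46% in violet, on the suggestion that “D ties up Q”, so on violet it parted from me.

Green held L 68.5% and D 21.1%; violet held L 34.8% and D 47.4%, with G counted in D in both, so my reckoned L for violet had stood too high.

    J + Q → Z (k = 0.00134 M⁻¹ s⁻¹, Ea = 51.0 kJ mol⁻¹)
    J + D ⇌ G, settled at all times (K = 1.30 M⁻¹, ΔH = −26.0 kJ mol⁻¹)
    L + J → D (k = 6.97 × 10⁻⁶ M⁻¹ s⁻¹, Ea = 74.0 kJ mol⁻¹)
    L + 2 J → E (k = 3.15 × 10⁻⁶ M⁻² s⁻¹, Ea = 88.0 kJ mol⁻¹)
    D ⇌ X (K = 0.430, k = 2.04 × 10⁻⁵ s⁻¹, Ea = 99.0 kJ mol⁻¹, ΔH = −32.0 kJ mol⁻¹)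
    (constants at 35 °C)

Violet's L lay below the line, and the share gave D 48.0%; violet read at 10 h still had L at 60.1%, above the line, with L in front and D 28.3% against a reckoned 29.4%. In violet L passed into D 2.7 times as fast as into E just after the start, and this ratio was higher at 7.51 h, at 6.9.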